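The numbers in the tables were computed with constants of no real substance; scatter was added.

**Product curve.** The product in flask maple reaches 56.6% at 8.00 min, and I want to know what the catalyst charge does to its rate at 20% conversion.

- maple: substrate 0.34 M; free catalyst 2 mol%; impurity 1.2 mM; the very flask that is asked about, followed so far
- flask: substrate 0.34 M; free catalyst 2 mol%; impurity 1.2 mM

maple run (percent of the substrate charged)

| time / min | product / % |
|---|---|
| 0.667 | 5.8 |
| 1.00 | 10.2 |
| 2.00 | 18.1 |
| 4.00 | 32.7 |
| 8.00 | 56.6 |

(readings scatter by 0.5 percentage points)

- the analysis behind the earlier runs scatters by 0.5 percentage points, standard deviation
- no earlier run changes the charge of free catalyst; that part of a forecast is a guess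

* factor on the rate of making product when 20% of the substrate are converted if free catalyst is charged twice over
* factor on the rate when 20% of the substrate are converted if free catalyst is charged at 0.4 mol% instead

**First instants.** Flask maple starts with 6.80 mM of free catalyst and 1.2 mM of impurity, so the impurity is less than the charge. I assume that each impurity takes one free catalyst at once and for good, which no reading here can test. The impurity is then the limiting reagent of that side reaction, and 5.60 mM stays at work. I call this W, the free catalyst charged minus the impurity charged.

**Middle.** Let k be the negative logarithm of the fraction of substrate left, divided by the time. It reads 0.0896 min⁻¹ at 0.667 min and 0.104 min⁻¹ at 8.00 min. The early value is soft, since a scatter of 0.5 percentage points sits on a reading of 5.8%. The curve looks pseudo-first-order, so the catalyst charge should enter through k.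

**Last readings.** No earlier run changes the charge of free catalyst, so these readings do not tell how k follows it, and taking k in proportion to W is my guess. With an innocent impurity as the zero of the scale, the factors are 2 and 0.200. With W, the doubled charge gives 2.21. The small charge of 1.36 mM leaves 0.160 mM, which gives 0.0286. I commit to these two.

**The forecast.** It says 2.1 and 0.1, and of its two limits for the small charge it writes: “I hedge between these”. Its second figure differs from mine.

**The result.** The flask gives 2.22 and 0.0285, against 2.21 and 0.0286 from W.

    substrate + free catalyst ⇌ catalyst intermediate (K = 4.50 M⁻¹, k = 0.580 M⁻¹ s⁻¹)
    catalyst intermediate → free catalyst + product (k = 0.320 s⁻¹)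
    free catalyst + impurity → spent catalyst (k = 1500 M⁻¹ s⁻¹)

In flask maple the impurity stands at 0% by 2.50 min, and free catalyst ends at 82.4% of the charge, where W predicts 82.4%. The conversion of free catalyst and impurity into spent catalyst is one part of the catalyst dependence. Run without that step, the flask's apparent order in free catalyst at 20% conversion falls from 1.2 to 1.0.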